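## Retrosynthetic overview

1. Target 33 ⇐ methyl ester 32 ⇐ Negishi coupling (C11–C12) of dioxane vinyl iodide 26 with the alkenylzinc from 29; the diene is installed only after the peroxide is in place.
2. The 1,2-dioxane (the only ring, closed in step 17) ⇐ 6-exo oxa-Michael closure (O–C3) of a C6 tertiary hydroperoxide onto the C2=C3 enoate; the hydroperoxide ⇐ Isayama–Mukaiyama hydroperoxysilylation of the C6 methylidene of 23.
3. 23 ⇐ ketone 16 by methylenation (C6), alkyne carboalumination–iodination (C10=C11) and C3 oxidation/Wittig olefination (C1–C2).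
4. Key C–C bond C5–C6: crossed Claisen condensation of the lithium enolate of ester 6 (fragment 1, C3–C5) with acid chloride 12 (fragment 2, C6–C11), then decarboxylation to 16.
5. Stereocentres: C4 by Evans alkylation; C8 from methyl (R)-3-methylglutarate; C3 by the chair-like cyclisation (trans to C4-Me); C6 is formed without control and the epimers are separated.

Atom labels C1–C14 follow the target chain (C1 = CO2H, C14 = CH2Ph).

Assumption: methyl (R)-3-methylglutarate 7 (≥ 98% ee, also obtainable by esterase hydrolysis of dimethyl 3-methylglutarate) is taken as a commercial starting material.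

## Route

Step 1
Reactants: 1 (4R)-4-benzyl-3-propanoyl-1,3-oxazolidin-2-one; 2 tert-butyl bromoacetate
Product: 4 tert-butyl (3S)-4-[(4R)-4-benzyl-2-oxo-1,3-oxazolidin-3-yl]-3-methyl-4-oxobutanoate, via sodium enolate 3 (not isolated)
Conditions: NaN(SiMe3)2, THF, −78 °C; then 2, −78 → −40 °C
Reagents that add atoms: none
Why: Evans asymmetric alkylation, in which the chelated (Z)-enolate is alkylated on the face opposite the benzyl group, setting C4 as (S) with dr > 95:5 (upgraded by crystallisation).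

Step 2
Reactants: 4 tert-butyl (3S)-4-[(4R)-4-benzyl-2-oxo-1,3-oxazolidin-3-yl]-3-methyl-4-oxobutanoate
Product: 5 tert-butyl (3S)-4-hydroxy-3-methylbutanoate
Conditions: LiBH4, H2O (1 equiv), Et2O, 0 °C
Reagents that add atoms: none
Why: Reductive removal of the auxiliary: the activated imide carbonyl is reduced to CH2OH much faster than the hindered tert-butyl ester, C4 is untouched and the oxazolidinone is recovered.

Step 3
Reactants: 5 tert-butyl (3S)-4-hydroxy-3-methylbutanoate
Product: 6 tert-butyl (3S)-4-[(tert-butyldiphenylsilyl)oxy]-3-methylbutanoate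
Conditions: t-BuPh2SiCl, imidazole, DMF, rt
Reagents that add atoms: tert-butyl(chloro)diphenylsilane, CC(C)(C)[Si](Cl)(c1ccccc1)c1ccccc1
Why: Silylation of the primary alcohol gives an ether that survives the amide base, CF3CO2H, the ylide and Me3Al used later.

Step 4
Reactants: 7 (3R)-5-methoxy-3-methyl-5-oxopentanoic acid [methyl (R)-3-methylglutarate]
Product: 8 methyl (3R)-5-hydroxy-3-methylpentanoate
Conditions: BH3·SMe2, THF, 0 °C → rt; MeOH quench
Reagents that add atoms: none
Why: Chemoselective borane reduction of the free carboxylic acid (via the acyloxyborane) in the presence of the methyl ester; the C8 stereocentre is carried over from 7.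

Step 5
Reactants: 8 methyl (3R)-5-hydroxy-3-methylpentanoate
Product: 9 methyl (3R)-3-methyl-5-oxopentanoate
Conditions: TEMPO (10 mol %), PhI(OAc)2, CH2Cl2, rt
Reagents that add atoms: none
Why: Oxoammonium (TEMPO) oxidation stops cleanly at the aldehyde and there is no α-stereocentre to epimerise.

Step 6
Reactants: 9 methyl (3R)-3-methyl-5-oxopentanoate
Product: 10 methyl (3R)-3-methylhex-5-ynoate
Conditions: dimethyl (1-diazo-2-oxopropyl)phosphonate, K2CO3, MeOH, 0 °C → rt
Reagents that add atoms: dimethyl (1-diazo-2-oxopropyl)phosphonate, COP(=O)(OC)C(=[N+]=[N-])C(C)=O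
Why: Seyferth–Gilbert homologation in the Ohira–Bestmann variant converts the aldehyde into the terminal alkyne (adds C11) under mild carbonate conditions.

Step 7
Reactants: 10 methyl (3R)-3-methylhex-5-ynoate
Product: 11 (3R)-3-methylhex-5-ynoic acid
Conditions: LiOH, THF/H2O, rt; then 1 M HCl
Reagents that add atoms: lithium hydroxide, [Li+].[OH-]
Why: Plain saponification; the stereocentre is β to the carboxyl and cannot epimerise.

Step 8
Reactants: 11 (3R)-3-methylhex-5-ynoic acid
Product: 12 (3R)-3-methylhex-5-ynoyl chloride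
Conditions: (COCl)2, DMF (cat.), CH2Cl2, 0 °C → rt; concentrated and used crude
Reagents that add atoms: oxalyl chloride, O=C(Cl)C(Cl)=O
Why: Vilsmeier-type activation of the acid gives the acylating partner for the condensation with only gaseous by-products.

Step 9
Reactants: 6 tert-butyl (3S)-4-[(tert-butyldiphenylsilyl)oxy]-3-methylbutanoate; 12 (3R)-3-methylhex-5-ynoyl chloride
Product: 14 tert-butyl (2RS,5R)-2-[(2S)-1-[(tert-butyldiphenylsilyl)oxy]propan-2-yl]-5-methyl-3-oxooct-7-ynoate, via lithium enolate 13 (not isolated)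
Conditions: 6 (2.2 equiv), LiN(iPr)2 (2.2 equiv), THF, −78 °C; then 12 (1.0 equiv), −78 °C; aq NH4Cl
Reagents that add atoms: none
Why: Crossed Claisen condensation: C-acylation of the ester enolate by the acid chloride forms the C5–C6 bond, the second equivalent of enolate deprotonates the β-keto ester to stop over-acylation (excess 6 is recovered), and the new C5 centre is irrelevant because it is removed in step 10.

Step 10
Reactants: 14 tert-butyl (2RS,5R)-2-[(2S)-1-[(tert-butyldiphenylsilyl)oxy]propan-2-yl]-5-methyl-3-oxooct-7-ynoate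
Product: 16 (2S,6R)-1-[(tert-butyldiphenylsilyl)oxy]-2,6-dimethylnon-8-yn-4-one, via β-keto acid 15 (not isolated)
Conditions: CF3CO2H/CH2Cl2 (1:4), 0 °C → rt; then toluene, 60 °C
Reagents that add atoms: none
Why: Acidolysis of the tert-butyl ester and decarboxylation of the β-keto acid through the six-membered transition state give the ketone; C4 and C8 are β to the carbonyl and cannot epimerise.

Step 11
Reactants: 16 (2S,6R)-1-[(tert-butyldiphenylsilyl)oxy]-2,6-dimethylnon-8-yn-4-one
Product: 17 tert-butyl{[(2S,6S)-2,6-dimethyl-4-methylidenenon-8-yn-1-yl]oxy}diphenylsilane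
Conditions: Ph3PCH3Br, KOtBu, THF, 0 °C → rt
Reagents that add atoms: methyltriphenylphosphonium bromide, C[P+](c1ccccc1)(c1ccccc1)c1ccccc1.[Br-]
Why: Wittig methylenation of an unhindered dialkyl ketone installs the C6 methylidene (the stereodescriptor at C8 changes only through CIP priorities).

Step 12
Reactants: 17 tert-butyl{[(2S,6S)-2,6-dimethyl-4-methylidenenon-8-yn-1-yl]oxy}diphenylsilane
Product: 19 tert-butyl{[(2S,6S,8E)-9-iodo-2,6,8-trimethyl-4-methylidenenon-8-en-1-yl]oxy}diphenylsilane, via alkenylalane 18 (not isolated)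
Conditions: Me3Al (3 equiv), Cp2ZrCl2 (0.3 equiv), CH2Cl2, 0 °C → rt; then I2, THF, −30 → 0 °C
Reagents that add atoms: trimethylaluminium, C[Al](C)C; iodine, [I][I]
Why: Negishi zirconium-catalysed carboalumination adds Me and Al syn across the terminal alkyne (Al at the terminus) and iodinolysis with retention gives the (E)-vinyl iodide; the 1,1-disubstituted alkene and silyl ether are inert.

Step 13
Reactants: 19 tert-butyl{[(2S,6S,8E)-9-iodo-2,6,8-trimethyl-4-methylidenenon-8-en-1-yl]oxy}diphenylsilane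
Product: 20 (2S,6S,8E)-9-iodo-2,6,8-trimethyl-4-methylidenenon-8-en-1-ol
Conditions: Bu4NF, THF, 0 °C → rt
Reagents that add atoms: none
Why: Fluoride cleavage of the silyl ether; nothing else in the molecule is fluoride-labile.

Step 14
Reactants: 20 (2S,6S,8E)-9-iodo-2,6,8-trimethyl-4-methylidenenon-8-en-1-ol
Product: 21 (2S,6S,8E)-9-iodo-2,6,8-trimethyl-4-methylidenenon-8-enal
Conditions: Dess–Martin periodinane, CH2Cl2, 0 °C → rt
Reagents that add atoms: none
Why: Dess–Martin oxidation gives the α-methyl aldehyde under near-neutral conditions, so C4 is not epimerised.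

Step 15
Reactants: 21 (2S,6S,8E)-9-iodo-2,6,8-trimethyl-4-methylidenenon-8-enal; 22 methyl (triphenyl-λ5-phosphanylidene)acetate
Product: 23 methyl (2E,4S,8S,10E)-11-iodo-4,8,10-trimethyl-6-methylideneundeca-2,10-dienoate
Conditions: CH2Cl2, rt
Reagents that add atoms: none
Why: Wittig olefination with a stabilised ylide is base-free and (E)-selective (> 95:5), giving the Michael acceptor without touching C4.

Step 16
Reactants: 23 methyl (2E,4S,8S,10E)-11-iodo-4,8,10-trimethyl-6-methylideneundeca-2,10-dienoate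
Product: 24 methyl (2E,4S,6RS,8R,10E)-11-iodo-4,6,8,10-tetramethyl-6-[(triethylsilyl)peroxy]undeca-2,10-dienoate
Conditions: Co(thd)2 (10 mol %; thd = 2,2,6,6-tetramethylheptane-3,5-dionate), Et3SiH (2 equiv), O2 (1 atm), ClCH2CH2Cl, rt
Reagents that add atoms: dioxygen, O=O; triethylsilane, CC[SiH](CC)CC
Why: Isayama–Mukaiyama hydroperoxysilylation: a cobalt hydride delivers H to the terminal CH2 of the electron-rich 1,1-disubstituted alkene (faster than to the enoate or the hindered vinyl iodide), and the tertiary C6 radical is trapped by O2 and silylated without facial control (C6 epimers about 1:1, separated in step 17).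

Step 17
Reactants: 24 methyl (2E,4S,6RS,8R,10E)-11-iodo-4,6,8,10-tetramethyl-6-[(triethylsilyl)peroxy]undeca-2,10-dienoate
Product: 26 methyl 2-[(3R,4S,6R)-6-[(2R,4E)-5-iodo-2,4-dimethylpent-4-en-1-yl]-4,6-dimethyl-1,2-dioxan-3-yl]acetate, via hydroperoxide 25 (not isolated)
Conditions: HCl (cat.), MeOH, 0 °C; then Et2NH, CF3CH2OH, rt; chromatography
Reagents that add atoms: none
Why: Methanolysis frees the hydroperoxide, which closes by amine-catalysed 6-exo-trig intramolecular oxa-Michael addition through a chair with the C4 methyl and the forming acetate arm equatorial, setting C3 as (R) (trans to C4-Me); chromatography removes the (6S)-epimer, so C6 (R) is secured here.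

Step 18
Reactants: 27 but-2-yn-1-ylbenzene
Product: 29 [(2E)-3-iodobut-2-en-1-yl]benzene, via alkenylzirconocene 28 (not isolated)
Conditions: Cp2Zr(H)Cl (2 equiv), THF, 50 °C; then I2, 0 °C
Reagents that add atoms: iodine, [I][I]
Why: Hydrozirconation is a syn addition that, under equilibrating conditions with excess reagent, places zirconium on the less hindered methyl-bearing carbon; iodinolysis with retention gives the (E)-iodide.

Step 19
Reactants: 29 [(2E)-3-iodobut-2-en-1-yl]benzene; 26 methyl 2-[(3R,4S,6R)-6-[(2R,4E)-5-iodo-2,4-dimethylpent-4-en-1-yl]-4,6-dimethyl-1,2-dioxan-3-yl]acetate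
Product: 32 methyl 2-[(3R,4S,6R)-4,6-dimethyl-6-[(2R,4E,6E)-2,4,6-trimethyl-8-phenylocta-4,6-dien-1-yl]-1,2-dioxan-3-yl]acetate, via alkenyllithium 30 (not isolated), via alkenylzinc chloride 31 (not isolated)
Conditions: 29 (1.5 equiv), t-BuLi (2 equiv per iodide), Et2O, −78 °C; ZnCl2, THF, −78 → 0 °C; then 26, Pd2(dba)3 (2.5 mol %), P(2-furyl)3 (10 mol %), THF, rt
Reagents that add atoms: none
Why: Negishi cross-coupling proceeds with retention at both alkenyl partners to give the (E,E)-diene, and the mild organozinc with a weakly nucleophilic phosphine should leave the dialkyl peroxide and the ester intact.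

Step 20
Reactants: 32 methyl 2-[(3R,4S,6R)-4,6-dimethyl-6-[(2R,4E,6E)-2,4,6-trimethyl-8-phenylocta-4,6-dien-1-yl]-1,2-dioxan-3-yl]acetate
Product: 33 2-[(3R,4S,6R)-4,6-dimethyl-6-[(2R,4E,6E)-2,4,6-trimethyl-8-phenylocta-4,6-dien-1-yl]-1,2-dioxan-3-yl]acetic acid
Conditions: LiOH, THF/H2O, 0 °C → rt; then cold 0.5 M HCl to pH 3
Reagents that add atoms: lithium hydroxide, [Li+].[OH-]
Why: Cold saponification is the standard way to free 1,2-dioxane-3-acetic acids; no stereocentre is involved.

## Compound list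

1 | (4R)-4-benzyl-3-propanoyl-1,3-oxazolidin-2-one | CCC(=O)N1[C@H](Cc2ccccc2)COC1=O | starting material
2 | tert-butyl bromoacetate | CC(C)(C)OC(=O)CBr | starting material
3 | sodium (1Z)-1-[(4R)-4-benzyl-2-oxo-1,3-oxazolidin-3-yl]prop-1-en-1-olate (sodium enolate of 1) | C/C=C(\[O-])N1[C@H](Cc2ccccc2)COC1=O.[Na+] | intermediate
4 | tert-butyl (3S)-4-[(4R)-4-benzyl-2-oxo-1,3-oxazolidin-3-yl]-3-methyl-4-oxobutanoate | CC(C)(C)OC(=O)C[C@H](C)C(=O)N1[C@H](Cc2ccccc2)COC1=O | intermediate
5 | tert-butyl (3S)-4-hydroxy-3-methylbutanoate | CC(C)(C)OC(=O)C[C@H](C)CO | intermediate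
6 | tert-butyl (3S)-4-[(tert-butyldiphenylsilyl)oxy]-3-methylbutanoate | CC(C)(C)OC(=O)C[C@H](C)CO[Si](c1ccccc1)(c1ccccc1)C(C)(C)C | intermediate
7 | (3R)-5-methoxy-3-methyl-5-oxopentanoic acid [methyl (R)-3-methylglutarate] | COC(=O)C[C@H](C)CC(=O)O | starting material
8 | methyl (3R)-5-hydroxy-3-methylpentanoate | COC(=O)C[C@H](C)CCO | intermediate
9 | methyl (3R)-3-methyl-5-oxopentanoate | COC(=O)C[C@H](C)CC=O | intermediate
10 | methyl (3R)-3-methylhex-5-ynoate | COC(=O)C[C@H](C)CC#C | intermediate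
11 | (3R)-3-methylhex-5-ynoic acid | OC(=O)C[C@H](C)CC#C | intermediate
12 | (3R)-3-methylhex-5-ynoyl chloride | ClC(=O)C[C@H](C)CC#C | intermediate
13 | lithium (3S)-1-tert-butoxy-4-[(tert-butyldiphenylsilyl)oxy]-3-methylbut-1-en-1-olate (lithium enolate of 6) | CC(C)(C)OC([O-])=C[C@H](C)CO[Si](c1ccccc1)(c1ccccc1)C(C)(C)C.[Li+] | intermediate
14 | tert-butyl (2RS,5R)-2-[(2S)-1-[(tert-butyldiphenylsilyl)oxy]propan-2-yl]-5-methyl-3-oxooct-7-ynoate | CC(C)(C)OC(=O)C(C(=O)C[C@H](C)CC#C)[C@H](C)CO[Si](c1ccccc1)(c1ccccc1)C(C)(C)C | intermediate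
15 | (2RS,5R)-2-[(2S)-1-[(tert-butyldiphenylsilyl)oxy]propan-2-yl]-5-methyl-3-oxooct-7-ynoic acid | OC(=O)C(C(=O)C[C@H](C)CC#C)[C@H](C)CO[Si](c1ccccc1)(c1ccccc1)C(C)(C)C | intermediate
16 | (2S,6R)-1-[(tert-butyldiphenylsilyl)oxy]-2,6-dimethylnon-8-yn-4-one | C#CC[C@@H](C)CC(=O)C[C@H](C)CO[Si](c1ccccc1)(c1ccccc1)C(C)(C)C | intermediate
17 | tert-butyl{[(2S,6S)-2,6-dimethyl-4-methylidenenon-8-yn-1-yl]oxy}diphenylsilane | C#CC[C@@H](C)CC(=C)C[C@H](C)CO[Si](c1ccccc1)(c1ccccc1)C(C)(C)C | intermediate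
18 | dimethyl{(1E,4S,8S)-9-[(tert-butyldiphenylsilyl)oxy]-2,4,8-trimethyl-6-methylidenenon-1-en-1-yl}alumane | C[Al](C)/C=C(\C)C[C@@H](C)CC(=C)C[C@H](C)CO[Si](c1ccccc1)(c1ccccc1)C(C)(C)C | intermediate
19 | tert-butyl{[(2S,6S,8E)-9-iodo-2,6,8-trimethyl-4-methylidenenon-8-en-1-yl]oxy}diphenylsilane | I/C=C(\C)C[C@@H](C)CC(=C)C[C@H](C)CO[Si](c1ccccc1)(c1ccccc1)C(C)(C)C | intermediate
20 | (2S,6S,8E)-9-iodo-2,6,8-trimethyl-4-methylidenenon-8-en-1-ol | I/C=C(\C)C[C@@H](C)CC(=C)C[C@H](C)CO | intermediate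
21 | (2S,6S,8E)-9-iodo-2,6,8-trimethyl-4-methylidenenon-8-enal | I/C=C(\C)C[C@@H](C)CC(=C)C[C@H](C)C=O | intermediate
22 | methyl (triphenyl-λ5-phosphanylidene)acetate | COC(=O)C=P(c1ccccc1)(c1ccccc1)c1ccccc1 | starting material
23 | methyl (2E,4S,8S,10E)-11-iodo-4,8,10-trimethyl-6-methylideneundeca-2,10-dienoate | I/C=C(\C)C[C@@H](C)CC(=C)C[C@H](C)/C=C/C(=O)OC | intermediate
24 | methyl (2E,4S,6RS,8R,10E)-11-iodo-4,6,8,10-tetramethyl-6-[(triethylsilyl)peroxy]undeca-2,10-dienoate (C6 epimers) | I/C=C(\C)C[C@@H](C)CC(C)(OO[Si](CC)(CC)CC)C[C@H](C)/C=C/C(=O)OC | intermediate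
25 | methyl (2E,4S,6RS,8R,10E)-6-hydroperoxy-11-iodo-4,6,8,10-tetramethylundeca-2,10-dienoate (C6 epimers) | I/C=C(\C)C[C@@H](C)CC(C)(OO)C[C@H](C)/C=C/C(=O)OC | intermediate
26 | methyl 2-[(3R,4S,6R)-6-[(2R,4E)-5-iodo-2,4-dimethylpent-4-en-1-yl]-4,6-dimethyl-1,2-dioxan-3-yl]acetate | I/C=C(\C)C[C@@H](C)C[C@]1(C)C[C@H](C)[C@@H](CC(=O)OC)OO1 | intermediate
27 | but-2-yn-1-ylbenzene (1-phenyl-2-butyne) | CC#CCc1ccccc1 | starting material
28 | chloridobis(cyclopentadienyl)[(2E)-4-phenylbut-2-en-2-yl]zirconium | C/C(=C\Cc1ccccc1)[Zr](Cl)(C1C=CC=C1)C1C=CC=C1 | intermediate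
29 | [(2E)-3-iodobut-2-en-1-yl]benzene | C/C(I)=C\Cc1ccccc1 | intermediate
30 | [(2Z)-4-phenylbut-2-en-2-yl]lithium (methyl cis to benzyl) | C/C([Li])=C\Cc1ccccc1 | intermediate
31 | chlorido[(2E)-4-phenylbut-2-en-2-yl]zinc | C/C([Zn]Cl)=C\Cc1ccccc1 | intermediate
32 | methyl 2-[(3R,4S,6R)-4,6-dimethyl-6-[(2R,4E,6E)-2,4,6-trimethyl-8-phenylocta-4,6-dien-1-yl]-1,2-dioxan-3-yl]acetate | CC(=C\Cc1ccccc1)/C=C(\C)C[C@@H](C)C[C@]1(C)C[C@H](C)[C@@H](CC(=O)OC)OO1 | intermediate
33 | 2-[(3R,4S,6R)-4,6-dimethyl-6-[(2R,4E,6E)-2,4,6-trimethyl-8-phenylocta-4,6-dien-1-yl]-1,2-dioxan-3-yl]acetic acid | CC(=C\Cc1ccccc1)/C=C(\C)C[C@@H](C)C[C@]1(C)C[C@H](C)[C@@H](CC(=O)O)OO1 | target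

## Step count and risks

Total steps: 20. Longest linear sequence: 16 steps (7 → 33 through steps 4–17, 19 and 20).

Step 9 (crossed Claisen condensation) is at risk because a β-branched ester enolate must be C-acylated by an enolisable acid chloride, so ketene formation and proton transfer can erode the yield. The fallback sets out from 6 and 10 and comes back at 16, exchanging the roles of the two fragments in a titanium-mediated crossed Claisen. CF3CO2H cleaves the tert-butyl ester of 6 to (3S)-4-[(tert-butyldiphenylsilyl)oxy]-3-methylbutanoic acid F1, and oxalyl chloride converts it into (3S)-4-[(tert-butyldiphenylsilyl)oxy]-3-methylbutanoyl chloride F2. F2 then acylates the titanium enolate of methyl ester 10 (TiCl4, Bu3N, N-methylimidazole, CH2Cl2, −45 °C) to give methyl (2RS,3R)-2-[(3S)-4-[(tert-butyldiphenylsilyl)oxy]-3-methylbutanoyl]-3-methylhex-5-ynoate F3. Krapcho demethoxycarbonylation (LiCl, wet DMSO, 130 °C) delivers ketone 16.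

Step 16 (hydroperoxysilylation) is at risk because the enoate and the vinyl iodide may compete for the cobalt hydride; in addition it gives no control at C6, so at most half of the material is carried on. The fallback sets out from 20 and comes back at 24, putting the peroxide in before the conjugated ester exists. The same Co(thd)2/Et3SiH/O2 conditions applied to alcohol 20 give (2S,4RS,6R,8E)-9-iodo-2,4,6,8-tetramethyl-4-[(triethylsilyl)peroxy]non-8-en-1-ol F4. Dess–Martin oxidation gives (2S,4RS,6R,8E)-9-iodo-2,4,6,8-tetramethyl-4-[(triethylsilyl)peroxy]non-8-enal F5, and Wittig reaction of F5 with 22 gives 24.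

Step 19 (Negishi coupling on the peroxide) is at risk because zerovalent palladium and phosphine can attack the O–O bond and both alkenyl partners are trisubstituted. The fallback sets out from 29 and comes back at 32, replacing the zinc reagent by an isolable tin reagent. Lithium–iodine exchange on 29 (t-BuLi, Et2O, −78 °C) and quenching with Bu3SnCl give tributyl[(2E)-4-phenylbut-2-en-2-yl]stannane F6. Stille coupling of F6 with 26 under phosphine-free, base-free conditions (Pd2(dba)3, AsPh3, DMF, 40 °C) gives 32.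

## Further compounds

F1 | step 9 | (3S)-4-[(tert-butyldiphenylsilyl)oxy]-3-methylbutanoic acid | OC(=O)C[C@H](C)CO[Si](c1ccccc1)(c1ccccc1)C(C)(C)C
F2 | step 9 | (3S)-4-[(tert-butyldiphenylsilyl)oxy]-3-methylbutanoyl chloride | ClC(=O)C[C@H](C)CO[Si](c1ccccc1)(c1ccccc1)C(C)(C)C
F3 | step 9 | methyl (2RS,3R)-2-[(3S)-4-[(tert-butyldiphenylsilyl)oxy]-3-methylbutanoyl]-3-methylhex-5-ynoate | COC(=O)C(C(=O)C[C@H](C)CO[Si](c1ccccc1)(c1ccccc1)C(C)(C)C)[C@H](C)CC#C
F4 | step 16 | (2S,4RS,6R,8E)-9-iodo-2,4,6,8-tetramethyl-4-[(triethylsilyl)peroxy]non-8-en-1-ol | I/C=C(\C)C[C@@H](C)CC(C)(OO[Si](CC)(CC)CC)C[C@H](C)CO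
F5 | step 16 | (2S,4RS,6R,8E)-9-iodo-2,4,6,8-tetramethyl-4-[(triethylsilyl)peroxy]non-8-enal | I/C=C(\C)C[C@@H](C)CC(C)(OO[Si](CC)(CC)CC)C[C@H](C)C=O
F6 | step 19 | tributyl[(2E)-4-phenylbut-2-en-2-yl]stannane | C/C(=C\Cc1ccccc1)[Sn](CCCC)(CCCC)CCCC
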